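The partner balance is the invariant here: each substrate molecule turned costs one partner, whichever hand it has. Partner is the limiting reagent, because its charge is smaller than the two substrates together.

| setting | north-west | east | north | flask |
|---|---|---|---|---|
| left-handed substrate | 6 mM | 9 mM | 12 mM | 12 mM |
| right-handed substrate | 6 mM | 9 mM | 12 mM | 12 mM |
| partner | 0.60 equiv | 0.60 equiv | 0.60 equiv | 0.600 equiv |
| free catalyst | 2 mol% | 2 mol% | 4 mol% | 2 mol% |
| remark | run made earlier | run made earlier | run made earlier |  |

| run | time / h | left-handed product / % |
|---|---|---|
| north-west | 2.00 | 1.7 |
| north-west | 5.00 | 4.8 |
| north-west | 10.0 | 7.8 |
| north-west | 15.0 | 9.0 |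
| east | 1.33 | 3.3 |
| east | 3.00 | 5.8 |
| east | 6.00 | 8.4 |
| east | 15.0 | 12.2 |
| north | 1.33 | 7.5 |
| north | 3.00 | 11.8 |
| north | 6.00 | 16.5 |
| north | 15.0 | 18.7 |

(each reading ± 0.5 percentage points)

- free catalyst is single-handed; left-handed substrate and right-handed substrate are mirror images of each other, charged as a racemate, each of them at the stated concentration

1. apparent order in free catalyst when 10% of the left-handed substrate and right-handed substrate together are converted (percent change of the rate of making left-handed product for one percent more free catalyst charged)
2. apparent order in partner when 10% of the left-handed substrate and right-handed substrate together are converted (percent change of the rate of making left-handed product for one percent more partner charged)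

First I take the main step by itself, with rate proportional to free catalyst, substrate left and partner left. At a fixed conversion the spent partner is a fixed amount. As a fraction of its charge, the partner left is

66.7%

I call this the fraction left. The order in free catalyst is then one. One percent more partner charged lifts the partner left by more than one percent, so the order in partner is

1.50

Next I add a loss of partner. The north-west run crawls from 7.8% to 9.0% with 70.0% of its partner not in left-handed product, and I read that as a loss needing no catalyst. The forecast reads it as an equilibrium instead. In the north run, 18.7% of left-handed product leaves this share of partner not in left-handed product: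

37.7%

That share still counts any right-handed product and any unspent partner, so I can only guess the loss. My guess for the flask at the asked conversion is 18.8% of its partner charge, half of that share. More catalyst arrives sooner and loses less, so the order in free catalyst becomes

1.39

I leave the order in partner near 1.50.

Last come the right-handed substrate and any bound catalyst. The first costs partner at the same price, so the fraction left stands. The second I cannot read from these runs.

The forecast says 1 and 1.8. Its partner order is above mine, “inflated by closeness to equilibrium”.

The flask gives 1.4 in free catalyst and 1.5 in partner.

    free catalyst + left-handed substrate ⇌ catalyst intermediate A (K = 31.0 L mol⁻¹, k = 6230 L mol⁻¹ h⁻¹)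
    free catalyst + right-handed substrate ⇌ catalyst intermediate B (K = 27.0 L mol⁻¹, k = 17700 L mol⁻¹ h⁻¹)
    partner + catalyst intermediate A → free catalyst + left-handed product (k = 2480 L mol⁻¹ h⁻¹)
    partner + catalyst intermediate B → free catalyst + right-handed product (k = 547 L mol⁻¹ h⁻¹)
    2 partner → self-condensation product (k = 9.79 L mol⁻¹ h⁻¹)

The flask reaches the asked conversion at 3.36 h. At 15.0 h its two products stand at 18.6% of the substrate charge. Scaling the spend behind the fraction left, the main steps leave this much partner:

38.1%

The flask holds 7.38%, a gap of 31 percentage points. Its 1.11 mM of self-condensation product, two partner each, is 30.8% of the partner charge.

All runs are simulated on assumed constants; noise was put on by code.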